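1. Starting material is conserved: theta's six forms add to 100 % at its last reading, so a point lost from one form appears in another.

all flasks: starting material 34 mM

| flask | partner | second reagent | third reagent | protic impurity | remark | time |
|---|---|---|---|---|---|---|
| zeta | 0.90 equiv | 0.95 equiv | 2 equiv | 0.46 mM | run made earlier |  |
| theta | 0.90 equiv | 0.95 equiv | 2 equiv | 1 mM | run made earlier |  |
| flask | 0.900 equiv | 0.950 equiv | 2.00 equiv | 0.680 mM |  | 2.5 min |

| run | time / s | intermediate A / % | intermediate B / % | side product A / % | target / % | side product B / % | starting material / % |
|---|---|---|---|---|---|---|---|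
| zeta | 15.0 | 17.3 | 2.4 | 25.2 | 0 | 12.2 | 41.0 |
| zeta | 40.0 | 9.3 | 2.5 | 31.6 | 2.2 | 34.1 | 18.5 |
| zeta | 80.0 | 2.4 | 0.9 | 33.4 | 5.6 | 49.7 | 7.9 |
| zeta | 120 | 1.7 | 0.5 | 32.9 | 6.5 | 55.7 | 4.1 |
| theta | 10.0 | 17.0 | 1.5 | 22.8 | 0.5 | 7.8 | 50.2 |
| theta | 20.0 | 15.4 | 2.5 | 27.9 | 1.2 | 18.7 | 32.6 |
| theta | 50.0 | 7.4 | 2.4 | 32.2 | 2.8 | 40.1 | 14.3 |
| theta | 120 | 1.1 | 0.6 | 33.6 | 5.1 | 55.6 | 4.1 |

(standard deviation of a reading: 0.5 percentage points)
- on the list of suspects stand: starting material + partner -> intermediate A; second reagent + intermediate A -> intermediate B; third reagent + intermediate B -> target; starting material + second reagent -> side product A; 2 second reagent -> self-condensation product; intermediate A -> side product B; third reagent + protic impurity -> quenched reagent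
- the largest share of what was charged as starting material, at 2.5 min belongs to (intermediate B / side product B / starting material / side product A / target / intermediate A)
- the largest share itself, whichever of these holds it, in percent of the starting material charged

2. For whoever takes over the flask: we call starting material plus intermediate A the pending share. At 120 s, zeta and theta average 5.50 % pending and 55.6 % side product B.

3. Don't correct for the protic impurity: at 0.46 mM and 1 mM, side product B differs by 0.1 percentage points, with a scatter of 0.5 points.

4. Between 50.0 s and 120 s, theta lost 17 points pending and gained 16 points side product B. That ratio, 0.939, is the capture share (a partition ratio): side product B gained per pending point lost.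

5. Zeta's late pending share falls at 0.0144 s⁻¹, so over the last 30.0 s our first round loses 2.4 points. Putting that back lowers the mean pending share, and the second round loses 1.9 points.

6. We therefore expect side product B at 57.4 % in the flask at 2.5 min.

7. The forecast says side product B at 57.5 %: “the impurity mainly changes the small target yield”.

8. The flask gives side product B at 56.8 %, 0.60 points below our reckoning.

    starting material + partner → intermediate A (k = 1.50 L mol⁻¹ s⁻¹)
    second reagent + intermediate A → intermediate B (k = 1.30 L mol⁻¹ s⁻¹)
    third reagent + intermediate B → target (k = 0.490 L mol⁻¹ s⁻¹)
    starting material + second reagent → side product A (k = 1.70 L mol⁻¹ s⁻¹)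
    2 second reagent → self-condensation product (k = 1.90 L mol⁻¹ s⁻¹)
    intermediate A → side product B (k = 0.0650 s⁻¹)
    third reagent + protic impurity → quenched reagent (k = 110 L mol⁻¹ s⁻¹)

The flask is not at rest at 2.50 min: its pending share is 3.27 %, and the capture share read from theta gives an estimate of 3.1 points still to reach side product B. At 25.0 min, side product B stands at 59.9 %, up 3 points, while starting material and intermediate A read 0 % and 0 %. The neighbour flask with 0.240 equiv of second reagent has 72.7 % side product B at 2.50 min and a pending share of 10.0 %, larger than the flask's, and the same capture share gives an estimate of 9.4 points still to come there.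

(The numbers in the tables are calculated with constants of no real substance; scatter was added.)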